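**Strategy**

Everything rests on disconnecting the C3–C4 bond of the dihydropyran ring. Neither carbon carries a carbon branch (C4 hangs on C4a of ring A, C3 on the gem-dimethyl carbon C2), so both can be termini of a ring-closing olefin metathesis. The precursor is an acetophenone with a vinyl group and a 1,1-dimethylallyl ether on neighbouring carbons of ring A. In one operation the metathesis closes the pyran ring and delivers a 2,2-dimethyl-2H-chromene, the best substrate class for (salen)MnCl epoxidation. That epoxidation sets C3 (R); hydrogenolysis of the benzylic C4–O bond leaves the C3 carbinol, and a Claisen–Schmidt condensation adds the 4-hydroxycinnamoyl arm.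

Key step: step 4

Assumption: tert-butyl 2-methylbut-3-en-2-yl carbonate (5) is taken as a catalogue reagent, like 1, 3 and 11.

**Route**

Step 1
Reactants: 1 1-(2,4-dihydroxy-6-methoxyphenyl)ethan-1-one
Product: 2 1-(2,4-dihydroxy-3-iodo-6-methoxyphenyl)ethan-1-one
Conditions: I2 (0.4 equiv), HIO3 (0.2 equiv), EtOH–H2O, rt
Reagents that add atoms: iodine II; iodic acid OI(=O)=O
Why: Electrophilic aromatic iodination is expected at C3, the site between the two hydroxyl groups and para to the methoxy group, which is the less hindered of the two activated positions; one iodonium equivalent limits di-iodination.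

Step 2
Reactants: 2 1-(2,4-dihydroxy-3-iodo-6-methoxyphenyl)ethan-1-one; 3 2-ethenyl-4,4,5,5-tetramethyl-1,3,2-dioxaborolane
Product: 4 1-(3-ethenyl-2,4-dihydroxy-6-methoxyphenyl)ethan-1-one
Conditions: PdCl2(dppf) (5 mol%), K2CO3, 1,4-dioxane–H2O, 80 °C
Reagents that add atoms: none
Why: Suzuki–Miyaura cross-coupling of the aryl iodide tolerates free phenols and the ketone and installs the vinyl group whose inner carbon becomes C4.

Step 3
Reactants: 4 1-(3-ethenyl-2,4-dihydroxy-6-methoxyphenyl)ethan-1-one; 5 tert-butyl 2-methylbut-3-en-2-yl carbonate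
Product: 6 1-[3-ethenyl-2-hydroxy-6-methoxy-4-(2-methylbut-3-en-2-yloxy)phenyl]ethan-1-one
Conditions: Pd(PPh3)4 (2 mol%), 4 Å MS, THF, 0 °C to rt
Reagents that add atoms: none
Why: Tsuji–Trost O-allylation, in which the (1,1-dimethylallyl)palladium complex from decarboxylative ionization of 5 should be captured at its tertiary terminus by the more acidic, non-chelated 4-phenoxide (kinetic branched ether), while the acetyl-chelated 2-OH stays free.

Step 4
Reactants: 6 1-[3-ethenyl-2-hydroxy-6-methoxy-4-(2-methylbut-3-en-2-yloxy)phenyl]ethan-1-one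
Product: 7 1-(5-hydroxy-7-methoxy-2,2-dimethyl-2H-chromen-6-yl)ethan-1-one
Conditions: second-generation Grubbs catalyst (H2IMes)(PCy3)Cl2Ru=CHPh (5 mol%), CH2Cl2 (0.005 M), 40 °C
Reagents that add atoms: none
Why: Olefin metathesis by the Chauvin mechanism: the ruthenium alkylidene loads onto one terminal vinyl group, forms a ruthenacyclobutane with the other and cycloreverts, so that the styrene carbon (C4) and the inner carbon of the 1,1-dimethylallyl ether (C3) become joined as the C3=C4 double bond and ethene is lost. The closest known reaction type is ring-closing metathesis of 2-vinylphenyl allyl ethers to 2H-chromenes. The one ring closed is the six-membered pyran ring, closed by ring-closing olefin metathesis between two monosubstituted alkenes, necessarily as the cis ring olefin. No stereocenter is formed; the step delivers the cis, aryl-conjugated olefin next to quaternary C2 on which the catalyst-controlled epoxidation of step 6 sets C3. The selectivity needed is cyclization over acyclic diene oligomerization and over thermal Claisen rearrangement of the tertiary allyl aryl ether; the ortho placement of the two alkenes, the gem-dimethyl group (Thorpe–Ingold effect), high dilution and 40 °C should secure it. The chelated phenol and the hindered aryl ketone are tolerated by ruthenium alkylidenes.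

Step 5
Reactants: 7 1-(5-hydroxy-7-methoxy-2,2-dimethyl-2H-chromen-6-yl)ethan-1-one
Product: 8 6-acetyl-7-methoxy-2,2-dimethyl-2H-chromen-5-yl acetate
Conditions: Ac2O, Et3N, DMAP (cat.), CH2Cl2, rt
Reagents that add atoms: acetic anhydride CC(=O)OC(C)=O
Why: DMAP-catalysed O-acylation masks the phenol against oxidation and lowers the electron density of ring A, so the benzylic epoxide of the next step is less prone to ionize.

Step 6
Reactants: 8 6-acetyl-7-methoxy-2,2-dimethyl-2H-chromen-5-yl acetate
Product: 9 (3R,4R)-6-acetyl-3,4-epoxy-7-methoxy-2,2-dimethyl-3,4-dihydro-2H-chromen-5-yl acetate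
Conditions: (R,R)-(salen)MnCl [salen = N,N'-bis(3,5-di-tert-butylsalicylidene)cyclohexane-1,2-diamine dianion] (5 mol%), mCPBA, NMO, CH2Cl2, −78 °C
Reagents that add atoms: 3-chloroperoxybenzoic acid (mCPBA) OOC(=O)c1cccc(Cl)c1
Why: Jacobsen–Katsuki epoxidation, in which the pentavalent oxomanganese salen species transfers oxygen to the cis C3=C4 olefin and the (R,R) catalyst is expected, as on other 2,2-dimethylchromenes, to give the (3R,4R)-oxide, which sets C3; ketone and ester are inert at −78 °C.

Step 7
Reactants: 9 (3R,4R)-6-acetyl-3,4-epoxy-7-methoxy-2,2-dimethyl-3,4-dihydro-2H-chromen-5-yl acetate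
Product: 10 (3R)-6-acetyl-3-hydroxy-7-methoxy-2,2-dimethyl-3,4-dihydro-2H-chromen-5-yl acetate
Conditions: H2 (1 atm), Pd/C (10 wt%), Et3N (trace), EtOAc, rt; crude 9 used directly
Reagents that add atoms: none
Why: Heterogeneous hydrogenolysis should cleave only the benzylic C4–O bond of the epoxide, so C4 becomes CH2 while the C3–O bond and its (R) configuration are untouched.

Step 8
Reactants: 10 (3R)-6-acetyl-3-hydroxy-7-methoxy-2,2-dimethyl-3,4-dihydro-2H-chromen-5-yl acetate; 11 4-(methoxymethoxy)benzaldehyde
Product: 13 (E)-1-[(3R)-3,5-dihydroxy-7-methoxy-2,2-dimethyl-3,4-dihydro-2H-chromen-6-yl]-3-[4-(methoxymethoxy)phenyl]prop-2-en-1-one, via deacetylated phenol ketone 12 (not isolated)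
Conditions: KOH (excess), EtOH–H2O, 0 °C to rt; then aq. HCl to pH 5
Reagents that add atoms: none
Why: Claisen–Schmidt condensation, in which hydroxide first cleaves the aryl acetate, the methyl ketone enolate then adds to the non-enolizable aldehyde and the aldol dehydrates (E1cB) to the (E)-enone; C3 is not epimerizable under base.

Step 9
Reactants: 13 (E)-1-[(3R)-3,5-dihydroxy-7-methoxy-2,2-dimethyl-3,4-dihydro-2H-chromen-6-yl]-3-[4-(methoxymethoxy)phenyl]prop-2-en-1-one
Product: 14 (E)-1-[(3R)-3,5-dihydroxy-7-methoxy-2,2-dimethyl-3,4-dihydro-2H-chromen-6-yl]-3-(4-hydroxyphenyl)prop-2-en-1-one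
Conditions: 3 M aq. HCl, MeOH, rt
Reagents that add atoms: none
Why: Acid-catalysed acetal exchange (methanolysis of the methoxymethyl ether) should free the phenol under conditions that leave the tertiary alkyl aryl ether, the secondary alcohol and the (E)-chalcone intact.

**Compound list**

1 | 1-(2,4-dihydroxy-6-methoxyphenyl)ethan-1-one | CC(=O)c1c(O)cc(O)cc1OC | starting material
2 | 1-(2,4-dihydroxy-3-iodo-6-methoxyphenyl)ethan-1-one | CC(=O)c1c(O)c(I)c(O)cc1OC | intermediate
3 | 2-ethenyl-4,4,5,5-tetramethyl-1,3,2-dioxaborolane | C=CB1OC(C)(C)C(C)(C)O1 | starting material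
4 | 1-(3-ethenyl-2,4-dihydroxy-6-methoxyphenyl)ethan-1-one | CC(=O)c1c(O)c(C=C)c(O)cc1OC | intermediate
5 | tert-butyl 2-methylbut-3-en-2-yl carbonate | CC(C)(C)OC(=O)OC(C)(C)C=C | starting material
6 | 1-[3-ethenyl-2-hydroxy-6-methoxy-4-(2-methylbut-3-en-2-yloxy)phenyl]ethan-1-one | CC(=O)c1c(O)c(C=C)c(OC(C)(C)C=C)cc1OC | intermediate
7 | 1-(5-hydroxy-7-methoxy-2,2-dimethyl-2H-chromen-6-yl)ethan-1-one | CC(=O)c1c(O)c2C=CC(C)(C)Oc2cc1OC | intermediate
8 | 6-acetyl-7-methoxy-2,2-dimethyl-2H-chromen-5-yl acetate | CC(=O)c1c(OC(C)=O)c2C=CC(C)(C)Oc2cc1OC | intermediate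
9 | (3R,4R)-6-acetyl-3,4-epoxy-7-methoxy-2,2-dimethyl-3,4-dihydro-2H-chromen-5-yl acetate | CC1(C)Oc2cc(OC)c(C(C)=O)c(OC(C)=O)c2[C@H]2O[C@@H]12 | intermediate
10 | (3R)-6-acetyl-3-hydroxy-7-methoxy-2,2-dimethyl-3,4-dihydro-2H-chromen-5-yl acetate | COc1cc2c(c(OC(C)=O)c1C(C)=O)C[C@@H](O)C(C)(C)O2 | intermediate
11 | 4-(methoxymethoxy)benzaldehyde | COCOc1ccc(C=O)cc1 | starting material
12 | 1-[(3R)-3,5-dihydroxy-7-methoxy-2,2-dimethyl-3,4-dihydro-2H-chromen-6-yl]ethan-1-one | COc1cc2c(c(O)c1C(C)=O)C[C@@H](O)C(C)(C)O2 | intermediate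
13 | (E)-1-[(3R)-3,5-dihydroxy-7-methoxy-2,2-dimethyl-3,4-dihydro-2H-chromen-6-yl]-3-[4-(methoxymethoxy)phenyl]prop-2-en-1-one | COc1cc2c(c(O)c1C(=O)/C=C/c1ccc(OCOC)cc1)C[C@@H](O)C(C)(C)O2 | intermediate
14 | (E)-1-[(3R)-3,5-dihydroxy-7-methoxy-2,2-dimethyl-3,4-dihydro-2H-chromen-6-yl]-3-(4-hydroxyphenyl)prop-2-en-1-one | COc1cc2c(c(O)c1C(=O)/C=C/c1ccc(O)cc1)C[C@@H](O)C(C)(C)O2 | target

**Step count and risks**

Total step count: 9. Longest linear sequence: 9 steps (1 to 14).

Steps most likely to fail:

Step 1. The iodination may lack positional selectivity: attack at C5 next to the methoxy group, or double iodination. The fallback sets out from 1 and fixes the position by mechanism instead of by ring electronics. The palladium-catalysed O-allylation of step 3 is run first on 1 with 5 and should give 1-[2-hydroxy-6-methoxy-4-(2-methylbut-3-en-2-yloxy)phenyl]ethan-1-one F1. Magnesium-phenoxide-directed ortho-formylation (MgCl2, Et3N, paraformaldehyde, THF, 60 °C) can only place the formyl group ortho to the one remaining phenol and should give 3-acetyl-2-hydroxy-4-methoxy-6-(2-methylbut-3-en-2-yloxy)benzaldehyde F2. Wittig methylenation (Ph3P=CH2, THF, 0 °C) then comes back to the route at 6.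

Step 3. The allylpalladium complex may be captured at its unsubstituted terminus, or the branched ether may equilibrate under palladium to the linear prenyl ether; C-allylation is also possible. The fallback sets out from 4 and avoids allylpalladium chemistry. Copper-catalysed propargylic etherification with 3-chloro-3-methylbut-1-yne (CuCl2·2H2O cat., DBU, MeCN, 0 °C) should give 1-[3-ethenyl-2-hydroxy-6-methoxy-4-(2-methylbut-3-yn-2-yloxy)phenyl]ethan-1-one F3. Semihydrogenation of the alkyne (H2, Pd/CaCO3 poisoned with Pb(OAc)2, quinoline) comes back to the route at 6.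

Step 6. The electron-rich benzylic epoxide may ionize during reaction or isolation (opening or rearrangement), and uncatalysed peracid epoxidation may erode the enantiomeric purity. The fallback sets out from 8 and uses the rearrangement on purpose. Uncatalysed epoxidation (mCPBA, NaHCO3, CH2Cl2, 0 °C) gives racemic 6-acetyl-3,4-epoxy-7-methoxy-2,2-dimethyl-3,4-dihydro-2H-chromen-5-yl acetate F4, which is not isolated. A Lewis acid (ZnI2 cat.) induces Meinwald rearrangement by 1,2-hydride shift from C3 to the benzylic C4 cation, giving 6-acetyl-7-methoxy-2,2-dimethyl-3-oxo-3,4-dihydro-2H-chromen-5-yl acetate F5. An (R)-selective ketoreductase (NADPH, propan-2-ol for cofactor recycling, buffer pH 7) reduces the C3 ketone and comes back to the route at 10. Both enantiomers of the oxide are thereby funnelled into the one carbinol configuration.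

Further compounds
F1 | step 1 | 1-[2-hydroxy-6-methoxy-4-(2-methylbut-3-en-2-yloxy)phenyl]ethan-1-one | CC(=O)c1c(O)cc(OC(C)(C)C=C)cc1OC
F2 | step 1 | 3-acetyl-2-hydroxy-4-methoxy-6-(2-methylbut-3-en-2-yloxy)benzaldehyde | CC(=O)c1c(O)c(C=O)c(OC(C)(C)C=C)cc1OC
F3 | step 3 | 1-[3-ethenyl-2-hydroxy-6-methoxy-4-(2-methylbut-3-yn-2-yloxy)phenyl]ethan-1-one | CC(=O)c1c(O)c(C=C)c(OC(C)(C)C#C)cc1OC
F4 | step 6 | racemic 6-acetyl-3,4-epoxy-7-methoxy-2,2-dimethyl-3,4-dihydro-2H-chromen-5-yl acetate | CC1(C)Oc2cc(OC)c(C(C)=O)c(OC(C)=O)c2C2OC12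
F5 | step 6 | 6-acetyl-7-methoxy-2,2-dimethyl-3-oxo-3,4-dihydro-2H-chromen-5-yl acetate | CC1(C)Oc2cc(OC)c(C(C)=O)c(OC(C)=O)c2CC1=O
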